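**Retrosynthetic overview**

1. Bonnaniol 18 comes from 17 by global MOM removal; the 3-OH of 17 comes from Rubottom oxidation of the C4 enol silane 15 of flavanone 14, trans to the C2 aryl group.
2. Ring C of 14 is cut at C2–C3 and O1–C8a: enol silane 10 of an o-fluoroaryl methyl ketone plus aldehyde 12, joined in one flask by an enantioselective Mukaiyama aldol and a desilylative ipso-substitution of fluoride.
3. Enabling feature: the C4 carbonyl of ring C is both α to C3 (enol silane nucleophile) and ortho to C8a of ring A (activation of C8a–F), while C8a is meta to O5 and O7; the O1=C2 unit of the aldehyde is stitched between C3 and C8a.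
4. Ketone 9 comes from 5-fluororesorcinol by two directed ortho-metalations of its bis-MOM ether: geranyl between the two oxygens (C6), acetyl next to fluorine (C4a), so the 6-geranyl pattern is fixed before ring C exists.
5. Ring order: rings A and B are bought (1 and 11); ring C is the only ring made (step 6).

Key step: step 6

In names, geranyl stands for (2E)-3,7-dimethylocta-2,6-dien-1-yl and MOM for methoxymethyl.
Assumption: the D-tryptophan-derived oxazaborolidinone is taken, by analogy with related aldehyde complexes, to expose the Si face of aldehyde 12; if a model aldol shows the opposite sense, its L-derived antipode is used.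

**Step 1**
Reactants: 1 5-fluorobenzene-1,3-diol
Product: 2 1-fluoro-3,5-bis(methoxymethoxy)benzene
Conditions: MOMCl, i-Pr2NEt, CH2Cl2, 0 → 23 °C
Reagents that add atoms: chloromethyl methyl ether, COCCl
Why: Base-mediated O-alkylation should give the bis-MOM ether, whose acetal oxygens direct both later lithiations and which survives base, fluoride and peroxide until the acidic last step.

**Step 2**
Reactants: 2 1-fluoro-3,5-bis(methoxymethoxy)benzene; 3 geranyl bromide
Product: 5 5-fluoro-2-geranyl-1,3-bis(methoxymethoxy)benzene, via aryllithium 4 (not isolated)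
Conditions: n-BuLi, THF, 0 °C; CuBr·SMe2 (20 mol%), then 3, −78 → 0 °C
Reagents that add atoms: none
Why: Directed ortho-metalation should occur at the carbon flanked by both OMOM groups (double coordination of n-BuLi), and copper-catalysed allylic substitution at the primary carbon of 3 then places the geranyl group between the two oxygens with the E alkene intact.

**Step 3**
Reactants: 5 5-fluoro-2-geranyl-1,3-bis(methoxymethoxy)benzene; 6 N-methoxy-N-methylacetamide
Product: 9 1-[6-fluoro-3-geranyl-2,4-bis(methoxymethoxy)phenyl]ethan-1-one, via aryllithium 7 (not isolated), via lithium hemiaminal alkoxide 8 (not isolated)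
Conditions: n-BuLi, THF, −78 °C; 6, −78 → −20 °C; H2O
Reagents that add atoms: none
Why: A second directed ortho-metalation at one of the two equivalent C–H positions flanked by F and OMOM (held at −78 °C so that the o-fluoroaryllithium does not lose LiF) is followed by acylation with the N-methoxy-N-methylamide, whose chelated tetrahedral adduct releases the ketone only on quench.

**Step 4**
Reactants: 9 1-[6-fluoro-3-geranyl-2,4-bis(methoxymethoxy)phenyl]ethan-1-one
Product: 10 {1-[6-fluoro-3-geranyl-2,4-bis(methoxymethoxy)phenyl]ethenyloxy}trimethylsilane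
Conditions: TMSOTf, Et3N, CH2Cl2, 0 °C
Reagents that add atoms: trimethylsilyl trifluoromethanesulfonate, C[Si](C)(C)OS(=O)(=O)C(F)(F)F
Why: Soft enolisation (silyl triflate and amine) of the methyl ketone, which has a single enolisable side, should give the terminal enol silane needed for the Mukaiyama aldol.

**Step 5**
Reactants: 11 4-hydroxybenzaldehyde
Product: 12 4-(methoxymethoxy)benzaldehyde
Conditions: MOMCl, i-Pr2NEt, CH2Cl2, 0 → 23 °C
Reagents that add atoms: chloromethyl methyl ether, COCCl
Why: Base-mediated O-alkylation masks the phenol as the same acid-labile MOM ether that is used on ring A.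

**Step 6**
Reactants: 10 {1-[6-fluoro-3-geranyl-2,4-bis(methoxymethoxy)phenyl]ethenyloxy}trimethylsilane; 12 4-(methoxymethoxy)benzaldehyde
Product: 14 (2S)-6-geranyl-5,7-bis(methoxymethoxy)-2-[4-(methoxymethoxy)phenyl]-2,3-dihydro-4H-chromen-4-one, via silyl aldol ether 13 (not isolated)
Conditions: (R)-2-butyl-4-(1H-indol-3-ylmethyl)-3-tosyl-1,3,2-oxazaborolidin-5-one (20 mol%), EtCN, −78 °C; then Bu4N[Ph3SiF2] (0.3 equiv), THF, −78 → 23 °C
Reagents that add atoms: none
Why: Proposed new method: the chiral boron Lewis acid binds aldehyde 12 and enol silane 10 adds to its Si face (Mukaiyama aldol, C2–C3) with silyl transfer to O1, so the aldol is stored at −78 °C as the configurationally safe silyl ether 13; fluoride then removes the silyl group, the O1 alkoxide adds to C8a (ipso to fluorine, ortho to the C4 carbonyl), and the σ-adduct expels fluoride (O1–C8a), which desilylates the next molecule of 13, so the second stage is a chain with Me3SiF as the only by-product. The closest known reaction types are the oxazaborolidinone-catalysed enantioselective Mukaiyama aldol of aryl methyl ketone enol silanes with aromatic aldehydes and the fluoride-catalysed etherification of silyl ethers with activated aryl fluorides, together with chromone and chromanone closures by substitution of fluoride ortho to a ketone; what is new is their coupling in one flask as an annulation. Ring C closes in the 6-exo-trig mode of the addition step at C8a. The only new stereocentre, C2, is set by the catalyst through the facial selectivity of the aldol and is not touched by the ring closure, because the O1–C2 bond is never broken. The step needs the ring closure to outrun retro-aldol cleavage and E1cB loss of silanolate; this is served by the intramolecular six-membered closure, by the low stationary concentration of alkoxide in the fluoride chain, and by the pattern of ring A, in which C8a is meta to both OMOM groups (nodal positions of the σ-adduct) and the charge is taken up by the C4 carbonyl.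

**Step 7**
Reactants: 14 (2S)-6-geranyl-5,7-bis(methoxymethoxy)-2-[4-(methoxymethoxy)phenyl]-2,3-dihydro-4H-chromen-4-one
Product: 15 (2S)-6-geranyl-5,7-bis(methoxymethoxy)-2-[4-(methoxymethoxy)phenyl]-4-(trimethylsilyloxy)-2H-chromene
Conditions: TMSOTf, Et3N, CH2Cl2, 0 °C
Reagents that add atoms: trimethylsilyl trifluoromethanesulfonate, C[Si](C)(C)OS(=O)(=O)C(F)(F)F
Why: Soft enolisation traps the C4 enol as its silane without a free enolate, which would open ring C by E1cB loss of the O1 phenoxide and erase C2.

**Step 8**
Reactants: 15 (2S)-6-geranyl-5,7-bis(methoxymethoxy)-2-[4-(methoxymethoxy)phenyl]-4-(trimethylsilyloxy)-2H-chromene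
Product: 17 (2R,3R)-6-geranyl-3-hydroxy-5,7-bis(methoxymethoxy)-2-[4-(methoxymethoxy)phenyl]-2,3-dihydro-4H-chromen-4-one, via silyloxy epoxide 16 (not isolated)
Conditions: DMDO (1.0 equiv), acetone/CH2Cl2, −78 °C; then AcOH, THF/H2O, 0 °C
Reagents that add atoms: dimethyldioxirane, CC1(C)OO1
Why: Rubottom oxidation: the electrophilic dioxirane should epoxidise the electron-rich enol silane far faster than the isolated trisubstituted alkenes at −78 °C and from the face opposite to the C2 aryl group, which sets C3 with O3 trans to the aryl group (2R,3R), and mild acid opens the silyloxy epoxide to the ketol.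

**Step 9**
Reactants: 17 (2R,3R)-6-geranyl-3-hydroxy-5,7-bis(methoxymethoxy)-2-[4-(methoxymethoxy)phenyl]-2,3-dihydro-4H-chromen-4-one
Product: 18 bonnaniol
Conditions: 3 M HCl, MeOH, 40 °C
Reagents that add atoms: none
Why: Acid-catalysed acetal methanolysis should remove the three aryl MOM groups, the trans ketol being the thermodynamic epimer and the low temperature limiting acid-induced cyclisation of the geranyl chain onto the flanking phenols.

**Compound list**

1 | 5-fluorobenzene-1,3-diol | Oc1cc(O)cc(F)c1 | starting material
2 | 1-fluoro-3,5-bis(methoxymethoxy)benzene | COCOc1cc(F)cc(OCOC)c1 | intermediate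
3 | geranyl bromide, (2E)-1-bromo-3,7-dimethylocta-2,6-diene | CC(C)=CCC/C(C)=C/CBr | starting material
4 | [4-fluoro-2,6-bis(methoxymethoxy)phenyl]lithium | [Li]c1c(OCOC)cc(F)cc1OCOC | intermediate
5 | 5-fluoro-2-geranyl-1,3-bis(methoxymethoxy)benzene | CC(C)=CCC/C(C)=C/Cc1c(OCOC)cc(F)cc1OCOC | intermediate
6 | N-methoxy-N-methylacetamide | CC(=O)N(C)OC | starting material
7 | [6-fluoro-3-geranyl-2,4-bis(methoxymethoxy)phenyl]lithium | CC(C)=CCC/C(C)=C/Cc1c(OCOC)cc(F)c([Li])c1OCOC | intermediate
8 | lithium 1-[6-fluoro-3-geranyl-2,4-bis(methoxymethoxy)phenyl]-1-[methoxy(methyl)amino]ethan-1-olate | CC(C)=CCC/C(C)=C/Cc1c(OCOC)cc(F)c(C(C)(O[Li])N(C)OC)c1OCOC | intermediate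
9 | 1-[6-fluoro-3-geranyl-2,4-bis(methoxymethoxy)phenyl]ethan-1-one | CC(C)=CCC/C(C)=C/Cc1c(OCOC)cc(F)c(C(C)=O)c1OCOC | intermediate
10 | {1-[6-fluoro-3-geranyl-2,4-bis(methoxymethoxy)phenyl]ethenyloxy}trimethylsilane | CC(C)=CCC/C(C)=C/Cc1c(OCOC)cc(F)c(C(=C)O[Si](C)(C)C)c1OCOC | intermediate
11 | 4-hydroxybenzaldehyde | O=Cc1ccc(O)cc1 | starting material
12 | 4-(methoxymethoxy)benzaldehyde | COCOc1ccc(C=O)cc1 | intermediate
13 | (3S)-1-[6-fluoro-3-geranyl-2,4-bis(methoxymethoxy)phenyl]-3-[4-(methoxymethoxy)phenyl]-3-(trimethylsilyloxy)propan-1-one | CC(C)=CCC/C(C)=C/Cc1c(OCOC)cc(F)c(C(=O)C[C@H](O[Si](C)(C)C)c2ccc(OCOC)cc2)c1OCOC | intermediate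
14 | (2S)-6-geranyl-5,7-bis(methoxymethoxy)-2-[4-(methoxymethoxy)phenyl]-2,3-dihydro-4H-chromen-4-one | CC(C)=CCC/C(C)=C/Cc1c(OCOC)cc2c(c1OCOC)C(=O)C[C@@H](c1ccc(OCOC)cc1)O2 | intermediate
15 | (2S)-6-geranyl-5,7-bis(methoxymethoxy)-2-[4-(methoxymethoxy)phenyl]-4-(trimethylsilyloxy)-2H-chromene | CC(C)=CCC/C(C)=C/Cc1c(OCOC)cc2c(c1OCOC)C(O[Si](C)(C)C)=C[C@@H](c1ccc(OCOC)cc1)O2 | intermediate
16 | 3,4-epoxide of 15, epoxide oxygen on the ring face opposite to the C2 aryl group, C2 configured as in 15 | CC(C)=CCC/C(C)=C/Cc1c(OCOC)cc2c(c1OCOC)[C@]3(O[Si](C)(C)C)O[C@@H]3[C@@H](c1ccc(OCOC)cc1)O2 | intermediate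
17 | (2R,3R)-6-geranyl-3-hydroxy-5,7-bis(methoxymethoxy)-2-[4-(methoxymethoxy)phenyl]-2,3-dihydro-4H-chromen-4-one | CC(C)=CCC/C(C)=C/Cc1c(OCOC)cc2c(c1OCOC)C(=O)[C@H](O)[C@@H](c1ccc(OCOC)cc1)O2 | intermediate
18 | bonnaniol, (2R,3R)-6-geranyl-3,5,7-trihydroxy-2-(4-hydroxyphenyl)-2,3-dihydro-4H-chromen-4-one | CC(C)=CCC/C(C)=C/Cc1c(O)cc2c(c1O)C(=O)[C@H](O)[C@@H](c1ccc(O)cc1)O2 | target

**Step count and risks**

Total step count: 9. Longest linear sequence: 8 steps (steps 1–4 and 6–9).

Steps most likely to fail:

Step 6 (proposed new method). After desilylation the free alkoxide may revert by retro-aldol cleavage and recombine without catalyst control, which would erode the enantiomeric purity. The silyl aldol ether may also lose silanolate by E1cB before the ring closes, and the ipso-substitution may be slow because the 2,6-disubstituted ketone is twisted out of conjugation. Enantiomeric purity would be checked at 14 and 17, both candidates for enrichment by crystallisation. The fallback uses known chemistry and sets out from ketone 9. Claisen formylation (HCO2Et, NaH, THF) should give 3-[6-fluoro-3-geranyl-2,4-bis(methoxymethoxy)phenyl]-3-oxopropanal F1. Its enolate oxygen displaces the ortho fluoride on warming with K2CO3 in DMF to give 6-geranyl-5,7-bis(methoxymethoxy)-4H-chromen-4-one F2. Enantioselective conjugate addition of 4-(methoxymethoxy)phenylboronic acid to this chromone (Pd(OCOCF3)2, 4-tert-butyl-2-(pyridin-2-yl)-4,5-dihydrooxazole in the antipode that gives the 2S product, NH4PF6, H2O, 1,2-dichloroethane, 60 °C) then comes back to the route at flavanone 14.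

Step 8. The dioxirane may also epoxidise the two trisubstituted alkenes of the geranyl chain, so that chemoselectivity for the enol silane is lost. The fallback sets out from flavanone 14 and bypasses 15. Deprotonation with KN(SiMe3)2 in THF at −78 °C is followed at once by 2-(phenylsulfonyl)-3-phenyloxaziridine; this reagent class hydroxylates enolates and leaves isolated alkenes alone at that temperature. The enolate is attacked anti to the C2 aryl group, and the short enolate lifetime at −78 °C limits E1cB opening of ring C. This comes back to the route at ketol 17.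

Step 2. Lithiation may leak to the carbon between fluorine and OMOM, which would carry the geranyl group to what becomes C8, and the allylic coupling may transpose. The fallback sets out from diol 1. Iodination between the two hydroxyls (I2, NaHCO3, H2O), the usual site for resorcinols under these conditions, should give 5-fluoro-2-iodobenzene-1,3-diol F3. MOM protection (MOMCl, i-Pr2NEt) gives 5-fluoro-2-iodo-1,3-bis(methoxymethoxy)benzene F4. Iodine–lithium exchange (n-BuLi, THF, −78 °C) then delivers aryllithium 4 regiospecifically, and geranylation as in step 2 comes back to the route at compound 5.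

**Further compounds**

F1 | step 6 | 3-[6-fluoro-3-geranyl-2,4-bis(methoxymethoxy)phenyl]-3-oxopropanal | CC(C)=CCC/C(C)=C/Cc1c(OCOC)cc(F)c(C(=O)CC=O)c1OCOC
F2 | step 6 | 6-geranyl-5,7-bis(methoxymethoxy)-4H-chromen-4-one | CC(C)=CCC/C(C)=C/Cc1c(OCOC)cc2occc(=O)c2c1OCOC
F0 | step 8 | none | none
F3 | step 2 | 5-fluoro-2-iodobenzene-1,3-diol | Oc1cc(F)cc(O)c1I
F4 | step 2 | 5-fluoro-2-iodo-1,3-bis(methoxymethoxy)benzene | COCOc1cc(F)cc(OCOC)c1I
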